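In the winter flask, closed and of constant volume, Z and Q, every form of Q counted, should add up to the charge. The sums run from 95.0% to 104%, which a scatter of 2 percentage points per reading allows, so Z goes to Q with no visible loss.

| flask | Z | remark | time |
|---|---|---|---|
| winter | 28 mM | run made earlier |  |
| Wednesday's | 25 mM |  | 12 min |
| Saturday's | 50 mM |  | 12 min |
| Thursday's | 100 mM |  | 12 min |
| Tuesday's | 200 mM |  | 12 min |

- winter (time / min: Q / %, Z / %): 0.667: 57, 42; 1.33: 79, 16; 2.00: 93, 11; 2.50: 93, 4; 3.00: 94, 1; 4.00: 100, 3

(readings scatter by 2 percentage points)

- what was read earlier has a scatter of 2 percentage points, one standard deviation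
- a reading or a percentage of Q counts all its forms, free or not
- the concentration of Q that is asked is that of its free form alone
- "hardly changes" means that all values lie within two and a half points (for a concentration: within two and a half percent of the largest)

- [Q] (only what is free in solution) at the end for Wednesday's, Saturday's, Thursday's, Tuesday's, in this order
- how the row runs (falls, then rises / hardly changes / falls all the way / rises all the way / rises, then falls)

The amount of Q in all forms at the end of each flask then follows from how much Z has gone. At 1.33 min the winter run keeps 16% of its Z, which for a first-order fall gives a rate constant of 1.38 min⁻¹. The reading at 0.667 min gives 1.30 min⁻¹, so the two agree within their scatter. The half-life is therefore 0.503 min, and 12 min holds 23.9 half-lives. That puts >99.9% of the charge through by then: this fraction of the charge gone from Z at the asked time is the reacted share.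

The weak link is the first order, read at 28 mM alone. Suppose the rate stopped growing above that charge and stayed at the early winter value of 38.6 mM min⁻¹. Tuesday's 200 mM would then need 5.18 min, less than the 12 min given, so even on that supposition Tuesday's Z is through in time.

This reckoning commits to Q in all forms of 25.0 mM for Wednesday's and 200 mM for Tuesday's. Free Q is a part of these amounts, so they are ceilings for it; the readings count all forms and do not show the free part.

The forecast sets free Q at the charges, 25 mM, 50 mM, 100 mM and 200 mM, a row that rises all the way: “My expectation is therefore free Q ≈ charge, with ranges stretched downward at high concentration for that risk.”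

Free Q ends at 4.20 mM, 4.20 mM, 4.20 mM and 4.20 mM, a row that hardly changes.

    Z → Q (k = 0.0210 s⁻¹)
    X ⇌ Q, rate k2*(cs2 - [Q]) while solid is left; crystals form when [Q] > cs2 (solubility = 4.20 mM, k = 0.290 s⁻¹)

Q also stands as crystals X, which the readings count within Q. Wednesday's reacted share gives 25.0 mM of Q in all forms, and 20.8 mM of that is X, 83.2% of the charge. Tuesday's reacted share gives 200 mM, and 196 mM of that is X, 97.9% of the charge.

The readings were computed for an exercise, and the scatter is random.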